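## Retrosynthetic overview

1. The furanone is the last ring: one operation converts a ten-membered 4,5-epoxy-2-yn-1-one 6,12-butenolide into the 1,4-epoxy-3-oxo-1,5-diene by vinylogous epoxide opening and transannular O4→C1 closure (glaucolide → hirsutinolide logic).
2. The ten-membered carbocycle and the lactone form together: an intramolecular NiCl2/CrCl2 coupling of a (Z)-β-iodoenoate (C7) with an epoxy aldehyde (C6) closes C6–C7, the bond that farnesyl diphosphate cyclisation makes in germacranes, and the alkoxide lactonises onto C12.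
3. The seco chain comes from C1–C2 alkynylation of an α-methyl aldehyde with a Sharpless epoxy-enynol (sets C4).
4. The tetrasubstituted iodoenoate with C13 comes from a three-component iodo-aldol of a 4-acyloxy-2-ynoate, formaldehyde and MgI2.
5. The ynoate comes from asymmetric propiolate addition (sets C8) to an aldehyde made by organocatalytic conjugate alkenylation of crotonaldehyde (sets C10).

Assumption: locants C1–C15 are germacrane locants (C4 = O-bearing quaternary carbon, C8 = acyloxy carbon, C10 = CH–CH3; target = 4S,5E,8S,10S); the carbinol centres C1 (step 9) and C6 (step 11) are carried as epimer mixtures because both become sp2 later, so they carry no stereo mark in the SMILES.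

Abbreviation: TBS = tert-butyl(dimethyl)silyl; "TBSOCH2-acryloyl" = 2-{[tert-butyl(dimethyl)silyl]oxymethyl}prop-2-enoyl.

## Route

Step 1
Reactants: 1 (Z)-3-methylpent-2-en-4-yn-1-ol
Product: 2 [(2S,3R)-3-ethynyl-3-methyloxiran-2-yl]methanol
Conditions: Ti(OiPr)4 (0.2 equiv), L-(+)-diethyl tartrate (0.25 equiv), t-BuOOH (2 equiv), 4 Å MS, CH2Cl2, −20 °C
Reagents that add atoms: tert-butyl hydroperoxide CC(C)(C)OO
Why: Sharpless asymmetric epoxidation, in which L-(+)-tartrate delivers oxygen to the same face as in nerol → (2S,3R)-epoxynerol, fixing the C4–O stereocentre that survives to the target (C5 is destroyed later).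

Step 2
Reactants: 3 (E)-but-2-enal; 4 potassium trifluoro[(E)-2-phenylethenyl]borate
Product: 5 (3S,4E)-3-methyl-5-phenylpent-4-enal
Conditions: (2R,5R)-5-benzyl-2-tert-butyl-3-methylimidazolidin-4-one·HCl (20 mol %), HF (1 equiv), DME, −20 °C
Reagents that add atoms: none
Why: Iminium-catalysed conjugate alkenylation with an alkenyl trifluoroborate (MacMillan organocatalytic vinylation), in which the imidazolidinone (antipode of the catalyst that gives (R)-3-arylbutanals) shields one face of the (E)-iminium so that C10 is set as S; the styryl group is a latent C1 aldehyde.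

Step 3
Reactants: 5 (3S,4E)-3-methyl-5-phenylpent-4-enal; 6 methyl prop-2-ynoate
Product: 7 methyl (4S,6S,7E)-4-hydroxy-6-methyl-8-phenyloct-7-en-2-ynoate
Conditions: (R)-BINOL (0.4 equiv), Et2Zn (4 equiv), HMPA (2 equiv), Ti(OiPr)4 (1 equiv), CH2Cl2, 23 °C
Reagents that add atoms: none
Why: BINOL/Ti(OiPr)4-promoted asymmetric alkynylzinc addition (Pu-type propiolate addition) under reagent control, the ligand antipode being the one that delivers the alkynyl group to the Re face to set C8 as S (the minor C8 epimer is a separable diastereomer; the other BINOL antipode is used if Mosher analysis shows the opposite sense).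

Step 4
Reactants: 8 ethyl 2-(hydroxymethyl)prop-2-enoate
Product: 9 ethyl 2-{[tert-butyl(dimethyl)silyl]oxymethyl}prop-2-enoate
Conditions: TBSCl, imidazole, DMF, 0 → 23 °C
Reagents that add atoms: tert-butyl(chloro)dimethylsilane CC(C)(C)[Si](C)(C)Cl
Why: Standard silyl ether formation, which masks the side-chain hydroxyl against the later oxidations.

Step 5
Reactants: 9 ethyl 2-{[tert-butyl(dimethyl)silyl]oxymethyl}prop-2-enoate
Product: 10 2-{[tert-butyl(dimethyl)silyl]oxymethyl}prop-2-enoic acid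
Conditions: LiOH·H2O, THF/H2O 3:1, 0 °C; then 1 M HCl to pH 4
Reagents that add atoms: lithium hydroxide [Li+].[OH-]
Why: Ester saponification under conditions that leave the primary TBS ether intact.

Step 6
Reactants: 7 methyl (4S,6S,7E)-4-hydroxy-6-methyl-8-phenyloct-7-en-2-ynoate; 10 2-{[tert-butyl(dimethyl)silyl]oxymethyl}prop-2-enoic acid
Product: 11 methyl (4S,6S,7E)-4-[(TBSOCH2-acryloyl)oxy]-6-methyl-8-phenyloct-7-en-2-ynoate
Conditions: DIC (1.3 equiv), DMAP (0.1 equiv), CH2Cl2, 0 °C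
Reagents that add atoms: none
Why: Steglich esterification with retention at C8, which installs the final C8 acyl group early so that it also protects O8.

Step 7
Reactants: 11 methyl (4S,6S,7E)-4-[(TBSOCH2-acryloyl)oxy]-6-methyl-8-phenyloct-7-en-2-ynoate
Product: 13 methyl (2Z,4S,6S,7E)-2-(acetoxymethyl)-4-[(TBSOCH2-acryloyl)oxy]-3-iodo-6-methyl-8-phenylocta-2,7-dienoate, via hydroxymethyl iodoenoate 12 (not isolated)
Conditions: MgI2 (1.5 equiv), monomeric CH2O (3 equiv, from cracked paraformaldehyde), CH2Cl2, −78 → −20 °C; then Ac2O, pyridine, DMAP (cat.), 0 °C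
Reagents that add atoms: magnesium diiodide [Mg+2].[I-].[I-]; formaldehyde C=O; acetic anhydride CC(=O)OC(C)=O
Why: Proposed new method: iodide adds to the β-carbon (C7) of the Mg-activated ynoate and the resulting magnesium allenolate is captured at C11 by formaldehyde on the side away from iodine (anti addition, as in NaI/AcOH hydroiodination of 2-ynoates), giving the (Z)-alkene with I cis to CO2Me before in-flask acetylation; the closest known reaction is the three-component iodo-aldol (β-iodo Morita–Baylis–Hillman) coupling of propiolates and ynones with aldehydes.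

Step 8
Reactants: 13 methyl (2Z,4S,6S,7E)-2-(acetoxymethyl)-4-[(TBSOCH2-acryloyl)oxy]-3-iodo-6-methyl-8-phenylocta-2,7-dienoate
Product: 14 methyl (2Z,4S,6S)-2-(acetoxymethyl)-4-[(TBSOCH2-acryloyl)oxy]-3-iodo-6-methyl-7-oxohept-2-enoate
Conditions: O3 (1.0 equiv, titrated), CH2Cl2, −78 °C; then PPh3, −78 → 23 °C
Reagents that add atoms: ozone [O-][O+]=O
Why: Chemoselective ozonolysis, since the electron-rich styryl alkene reacts far faster than the acrylate and the tetrasubstituted iodoenoate, unveiling the C1 aldehyde without touching C10.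

Step 9
Reactants: 14 methyl (2Z,4S,6S)-2-(acetoxymethyl)-4-[(TBSOCH2-acryloyl)oxy]-3-iodo-6-methyl-7-oxohept-2-enoate; 2 [(2S,3R)-3-ethynyl-3-methyloxiran-2-yl]methanol
Product: 15 methyl (2Z,4S,6S)-2-(acetoxymethyl)-4-[(TBSOCH2-acryloyl)oxy]-7-hydroxy-9-[(2R,3S)-3-(hydroxymethyl)-2-methyloxiran-2-yl]-3-iodo-6-methylnon-2-en-8-ynoate (C7 epimers)
Conditions: Zn(OTf)2 (2.5 equiv), Et3N (3 equiv), toluene, 23 °C
Reagents that add atoms: none
Why: Carreira-type zinc acetylide addition to the aldehyde under mild amine conditions that tolerate the esters, the vinyl iodide and the α-stereocentre (C10); the new C1 carbinol configuration is irrelevant.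

Step 10
Reactants: 15 methyl (2Z,4S,6S)-2-(acetoxymethyl)-4-[(TBSOCH2-acryloyl)oxy]-7-hydroxy-9-[(2R,3S)-3-(hydroxymethyl)-2-methyloxiran-2-yl]-3-iodo-6-methylnon-2-en-8-ynoate
Product: 16 methyl (2Z,4S,6S)-2-(acetoxymethyl)-4-[(TBSOCH2-acryloyl)oxy]-9-[(2R,3R)-3-formyl-2-methyloxiran-2-yl]-7-hydroxy-3-iodo-6-methylnon-2-en-8-ynoate (C7 epimers)
Conditions: TEMPO (0.15 equiv), PhI(OAc)2 (1.2 equiv), CH2Cl2, 0 → 23 °C
Reagents that add atoms: none
Why: Oxoammonium (TEMPO/PhI(OAc)2) oxidation is selective for the primary epoxy alcohol over the secondary propargylic alcohol, which is kept at C1 so that the vinyl metal of step 11 cannot close a five-membered ring onto a C1 ketone.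

Step 11
Reactants: 16 methyl (2Z,4S,6S)-2-(acetoxymethyl)-4-[(TBSOCH2-acryloyl)oxy]-9-[(2R,3R)-3-formyl-2-methyloxiran-2-yl]-7-hydroxy-3-iodo-6-methylnon-2-en-8-ynoate
Product: 18 (4R,5S,8S,10S)-13-acetoxy-8-[(TBSOCH2-acryloyl)oxy]-4,5-epoxy-1-hydroxygermacr-7(11)-en-2-yn-6,12-olide (C1/C6 epimers), via macrocyclic hydroxy ester 17 (not isolated)
Conditions: CrCl2 (8 equiv), NiCl2 (0.1 equiv), DMSO/THF 1:3, 0.002 M (syringe pump), 23 °C; aq. NH4Cl; PPTS (cat.), CH2Cl2, 23 °C
Reagents that add atoms: none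
Why: Intramolecular Nozaki–Hiyama–Kishi reaction, in which zerovalent nickel inserts into the C7–I bond, the alkenyl group passes to trivalent chromium and adds only to the C6 aldehyde with retention of alkene geometry, so the C6 alkoxide sits cis to CO2Me and lactonises to the butenolide; the cis-epoxide and the alkyne pre-organise the ten-membered ring, and the C6 centre is destroyed in step 13.

Step 12
Reactants: 18 (4R,5S,8S,10S)-13-acetoxy-8-[(TBSOCH2-acryloyl)oxy]-4,5-epoxy-1-hydroxygermacr-7(11)-en-2-yn-6,12-olide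
Product: 19 (4R,5S,8S,10S)-13-acetoxy-8-[(TBSOCH2-acryloyl)oxy]-4,5-epoxy-1-oxogermacr-7(11)-en-2-yn-6,12-olide (C6 epimers)
Conditions: Dess–Martin periodinane (1.5 equiv), NaHCO3, CH2Cl2, 0 °C
Reagents that add atoms: none
Why: Buffered Dess–Martin oxidation of the only free (propargylic) alcohol gives the ynone without base, so the C10 α-stereocentre is not epimerised.

Step 13
Reactants: 19 (4R,5S,8S,10S)-13-acetoxy-8-[(TBSOCH2-acryloyl)oxy]-4,5-epoxy-1-oxogermacr-7(11)-en-2-yn-6,12-olide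
Product: 22 O-TBS ether of the target (4S,5E,8S,10S), via hydroxy ynone 20 (not isolated), via 1,3-diketone 21 (not isolated)
Conditions: DBU (0.2 equiv), CH2Cl2, −40 → 0 °C; then CSA (0.25 equiv); then Ph3PAuNTf2 (5 mol %), H2O (2 equiv), 23 °C
Reagents that add atoms: water O
Why: Base-catalysed vinylogous E1cB opening of the epoxide from the butenolide dienolate (the glaucolide → hirsutinolide rearrangement) keeps the C4–O bond set in step 1 and gives the only C5=C6 geometry the ring allows, after which gold-catalysed hydration of the strained ynone at C3 and transannular hemiketalisation–dehydration of the C4 hydroxyl onto C1 (hydroxy-ynone → 3(2H)-furanone cyclisation) close the furanone.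

Step 14
Reactants: 22 O-TBS ether of the target
Product: 23 CNP0193735.1, (4S,5E,8S,10S)-13-acetoxy-1,4-epoxy-8-{[2-(hydroxymethyl)prop-2-enoyl]oxy}-3-oxogermacra-1,5,7(11)-trien-6,12-olide
Conditions: HF·pyridine, pyridine, THF, 0 °C
Reagents that add atoms: none
Why: Buffered fluoride desilylation removes the primary TBS ether without touching the allylic acetate, the enol lactone or the furanone.

## Compound list

1 | (Z)-3-methylpent-2-en-4-yn-1-ol | C#C/C(C)=C\CO | starting material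
2 | [(2S,3R)-3-ethynyl-3-methyloxiran-2-yl]methanol | C#C[C@@]1(C)O[C@H]1CO | intermediate
3 | (E)-but-2-enal | C/C=C/C=O | starting material
4 | potassium trifluoro[(E)-2-phenylethenyl]borate | [K+].F[B-](F)(F)/C=C/c1ccccc1 | starting material
5 | (3S,4E)-3-methyl-5-phenylpent-4-enal | O=CC[C@H](C)/C=C/c1ccccc1 | intermediate
6 | methyl prop-2-ynoate | C#CC(=O)OC | starting material
7 | methyl (4S,6S,7E)-4-hydroxy-6-methyl-8-phenyloct-7-en-2-ynoate | COC(=O)C#C[C@@H](O)C[C@H](C)/C=C/c1ccccc1 | intermediate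
8 | ethyl 2-(hydroxymethyl)prop-2-enoate | C=C(CO)C(=O)OCC | starting material
9 | ethyl 2-{[tert-butyl(dimethyl)silyl]oxymethyl}prop-2-enoate | C=C(CO[Si](C)(C)C(C)(C)C)C(=O)OCC | intermediate
10 | 2-{[tert-butyl(dimethyl)silyl]oxymethyl}prop-2-enoic acid | C=C(CO[Si](C)(C)C(C)(C)C)C(=O)O | intermediate
11 | methyl (4S,6S,7E)-4-[(TBSOCH2-acryloyl)oxy]-6-methyl-8-phenyloct-7-en-2-ynoate | COC(=O)C#C[C@@H](OC(=O)C(=C)CO[Si](C)(C)C(C)(C)C)C[C@H](C)/C=C/c1ccccc1 | intermediate
12 | methyl (2Z,4S,6S,7E)-4-[(TBSOCH2-acryloyl)oxy]-2-(hydroxymethyl)-3-iodo-6-methyl-8-phenylocta-2,7-dienoate | COC(=O)/C(CO)=C(\I)[C@@H](OC(=O)C(=C)CO[Si](C)(C)C(C)(C)C)C[C@H](C)/C=C/c1ccccc1 | intermediate (not isolated)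
13 | methyl (2Z,4S,6S,7E)-2-(acetoxymethyl)-4-[(TBSOCH2-acryloyl)oxy]-3-iodo-6-methyl-8-phenylocta-2,7-dienoate | COC(=O)/C(COC(C)=O)=C(\I)[C@@H](OC(=O)C(=C)CO[Si](C)(C)C(C)(C)C)C[C@H](C)/C=C/c1ccccc1 | intermediate
14 | methyl (2Z,4S,6S)-2-(acetoxymethyl)-4-[(TBSOCH2-acryloyl)oxy]-3-iodo-6-methyl-7-oxohept-2-enoate | COC(=O)/C(COC(C)=O)=C(\I)[C@@H](OC(=O)C(=C)CO[Si](C)(C)C(C)(C)C)C[C@H](C)C=O | intermediate
15 | methyl (2Z,4S,6S)-2-(acetoxymethyl)-4-[(TBSOCH2-acryloyl)oxy]-7-hydroxy-9-[(2R,3S)-3-(hydroxymethyl)-2-methyloxiran-2-yl]-3-iodo-6-methylnon-2-en-8-ynoate, C7 epimers | COC(=O)/C(COC(C)=O)=C(\I)[C@@H](OC(=O)C(=C)CO[Si](C)(C)C(C)(C)C)C[C@H](C)C(O)C#C[C@@]1(C)O[C@H]1CO | intermediate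
16 | methyl (2Z,4S,6S)-2-(acetoxymethyl)-4-[(TBSOCH2-acryloyl)oxy]-9-[(2R,3R)-3-formyl-2-methyloxiran-2-yl]-7-hydroxy-3-iodo-6-methylnon-2-en-8-ynoate, C7 epimers | COC(=O)/C(COC(C)=O)=C(\I)[C@@H](OC(=O)C(=C)CO[Si](C)(C)C(C)(C)C)C[C@H](C)C(O)C#C[C@@]1(C)O[C@H]1C=O | intermediate
17 | methyl (4R,5S,8S,10S)-13-acetoxy-8-[(TBSOCH2-acryloyl)oxy]-4,5-epoxy-1,6-dihydroxygermacr-7(11)-en-2-yn-12-oate, C1 and C6 epimers | C=C(CO[Si](C)(C)C(C)(C)C)C(=O)O[C@H]1C[C@H](C)C(O)C#C[C@@]2(C)O[C@H]2C(O)/C1=C(/COC(C)=O)C(=O)OC | intermediate (not isolated)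
18 | (4R,5S,8S,10S)-13-acetoxy-8-[(TBSOCH2-acryloyl)oxy]-4,5-epoxy-1-hydroxygermacr-7(11)-en-2-yn-6,12-olide, C1 and C6 epimers | C=C(CO[Si](C)(C)C(C)(C)C)C(=O)O[C@H]1C[C@H](C)C(O)C#C[C@@]2(C)O[C@H]2C3OC(=O)C(COC(C)=O)=C31 | intermediate
19 | (4R,5S,8S,10S)-13-acetoxy-8-[(TBSOCH2-acryloyl)oxy]-4,5-epoxy-1-oxogermacr-7(11)-en-2-yn-6,12-olide, C6 epimers | C=C(CO[Si](C)(C)C(C)(C)C)C(=O)O[C@H]1C[C@H](C)C(=O)C#C[C@@]2(C)O[C@H]2C3OC(=O)C(COC(C)=O)=C31 | intermediate
20 | (4S,5E,8S,10S)-13-acetoxy-8-[(TBSOCH2-acryloyl)oxy]-4-hydroxy-1-oxogermacra-5,7(11)-dien-2-yn-6,12-olide | C=C(CO[Si](C)(C)C(C)(C)C)C(=O)O[C@H]1C[C@H](C)C(=O)C#C[C@@](C)(O)/C=C3/OC(=O)C(COC(C)=O)=C31 | intermediate (not isolated)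
21 | (4S,5E,8S,10S)-13-acetoxy-8-[(TBSOCH2-acryloyl)oxy]-4-hydroxy-1,3-dioxogermacra-5,7(11)-dien-6,12-olide | C=C(CO[Si](C)(C)C(C)(C)C)C(=O)O[C@H]1C[C@H](C)C(=O)CC(=O)[C@@](C)(O)/C=C3/OC(=O)C(COC(C)=O)=C31 | intermediate (not isolated)
22 | (4S,5E,8S,10S)-13-acetoxy-8-[(TBSOCH2-acryloyl)oxy]-1,4-epoxy-3-oxogermacra-1,5,7(11)-trien-6,12-olide | C=C(CO[Si](C)(C)C(C)(C)C)C(=O)O[C@H]1C[C@H](C)C2=CC(=O)[C@](C)(/C=C3/OC(=O)C(COC(C)=O)=C31)O2 | intermediate
23 | CNP0193735.1, (4S,5E,8S,10S)-13-acetoxy-1,4-epoxy-8-{[2-(hydroxymethyl)prop-2-enoyl]oxy}-3-oxogermacra-1,5,7(11)-trien-6,12-olide | C=C(CO)C(=O)O[C@H]1C[C@H](C)C2=CC(=O)[C@](C)(/C=C3/OC(=O)C(COC(C)=O)=C31)O2 | target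

## Step count and risk

Total step count: 14. Longest linear sequence: 11 (steps 2, 3, 6, 7, 8, 9, 10, 11, 12, 13, 14).

The three steps most likely to fail:

**Step 7 (three-component iodo-aldol).** An internal 4-acyloxy-2-ynoate with formaldehyde is an untested substrate pair; conversion may be poor, the styryl group may undergo a Prins reaction, and the geometry must be Z (I cis to CO2Me) or step 11 cannot lactonise. Fallback, setting out from 11 and coming back at 13: the vinyl electrophile is built from a ketone instead of from the alkyne. Gold-catalysed, acyloxy-assisted hydration of 11 (Ph3PAuNTf2, H2O, dioxane) gives methyl (4S,6S,7E)-4-[(TBSOCH2-acryloyl)oxy]-6-methyl-3-oxo-8-phenyloct-7-enoate F1. Amine-catalysed α-methylenation with formaldehyde gives the 2-methylidene-3-oxo ester F2, used at once. Conjugate addition of acetate (LiOAc, LiOTf) and O-triflation of the chelated enolate (PhNTf2) give the (Z)-enol triflate F3, whose geometry follows the known chelation-controlled Z-triflation of α-substituted β-keto esters. Nickel-catalysed triflate-to-iodide exchange (NaI, Ni(OAc)2·4H2O, cod) then gives 13; F3 could also enter step 11 chemistry directly, since enol triflates are competent in NiCl2/CrCl2 couplings.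

**Step 11 (ten-membered ring closure at C6–C7).** Risks are oligomerisation, reduction of the epoxy aldehyde by CrCl2, and strain from the in-ring alkyne. Fallback, setting out from 13 (with 2) and coming back at 18: the C6–C7 bond and the lactone are made intermolecularly and the ring is closed at C1–C2 instead. Oxidation of 2 (TEMPO, PhI(OAc)2) gives (2R,3R)-3-ethynyl-3-methyloxirane-2-carbaldehyde F4. CrCl2/NiCl2 coupling of 13 with F4 and lactonisation give the open-chain butenolide F5. AgNO3/NIS converts the terminal alkyne into the iodoalkyne F6, and ozonolysis of the styryl group gives the iodoalkyne aldehyde F7. CrCl2/NiCl2 at high dilution then closes the ring by iodoalkyne–aldehyde addition, a reaction well established for strained ten-membered cycloalkynes, to give 18.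

**Step 13 (one-flask epoxide opening and furanone closure).** DBU may epimerise C10 of the ynone, the dienolate may lose the C13 acetate instead of opening the epoxide (this should be reversible in an aprotic medium), and the gold step may be inhibited by the amine salt. Fallback, setting out from 18 and coming back at 22: the base step is moved to the carbinol stage, where C10 is not acidic and the alkyne is not an electrophile. Catalytic DBU on 18 gives the (4S,5E)-1,4-dihydroxy dienolide F8. MnO2 oxidises only the secondary propargylic alcohol to give 20, which is isolated. Ph3PAuNTf2 with water then closes the furanone through 21 to give 22.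

## Further compounds

F1 | step 7 | methyl (4S,6S,7E)-4-[(TBSOCH2-acryloyl)oxy]-6-methyl-3-oxo-8-phenyloct-7-enoate | COC(=O)CC(=O)[C@@H](OC(=O)C(=C)CO[Si](C)(C)C(C)(C)C)C[C@H](C)/C=C/c1ccccc1
F2 | step 7 | methyl (4S,6S,7E)-4-[(TBSOCH2-acryloyl)oxy]-6-methyl-2-methylidene-3-oxo-8-phenyloct-7-enoate | COC(=O)C(=C)C(=O)[C@@H](OC(=O)C(=C)CO[Si](C)(C)C(C)(C)C)C[C@H](C)/C=C/c1ccccc1
F3 | step 7 | methyl (2Z,4S,6S,7E)-2-(acetoxymethyl)-4-[(TBSOCH2-acryloyl)oxy]-6-methyl-8-phenyl-3-{[(trifluoromethyl)sulfonyl]oxy}octa-2,7-dienoate | COC(=O)/C(COC(C)=O)=C(\OS(=O)(=O)C(F)(F)F)[C@@H](OC(=O)C(=C)CO[Si](C)(C)C(C)(C)C)C[C@H](C)/C=C/c1ccccc1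
F4 | step 11 | (2R,3R)-3-ethynyl-3-methyloxirane-2-carbaldehyde | C#C[C@@]1(C)O[C@H]1C=O
F5 | step 11 | 3-(acetoxymethyl)-5-[(2S,3R)-3-ethynyl-3-methyloxiran-2-yl]-4-{(1S,3S,4E)-3-methyl-5-phenyl-1-[(TBSOCH2-acryloyl)oxy]pent-4-en-1-yl}furan-2(5H)-one, C5 epimers | C#C[C@@]1(C)O[C@H]1C2OC(=O)C(COC(C)=O)=C2[C@@H](OC(=O)C(=C)CO[Si](C)(C)C(C)(C)C)C[C@H](C)/C=C/c1ccccc1
F6 | step 11 | 3-(acetoxymethyl)-5-[(2S,3R)-3-(iodoethynyl)-3-methyloxiran-2-yl]-4-{(1S,3S,4E)-3-methyl-5-phenyl-1-[(TBSOCH2-acryloyl)oxy]pent-4-en-1-yl}furan-2(5H)-one, C5 epimers | IC#C[C@@]1(C)O[C@H]1C2OC(=O)C(COC(C)=O)=C2[C@@H](OC(=O)C(=C)CO[Si](C)(C)C(C)(C)C)C[C@H](C)/C=C/c1ccccc1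
F7 | step 11 | 3-(acetoxymethyl)-5-[(2S,3R)-3-(iodoethynyl)-3-methyloxiran-2-yl]-4-{(1S,3S)-3-methyl-4-oxo-1-[(TBSOCH2-acryloyl)oxy]butyl}furan-2(5H)-one, C5 epimers | IC#C[C@@]1(C)O[C@H]1C2OC(=O)C(COC(C)=O)=C2[C@@H](OC(=O)C(=C)CO[Si](C)(C)C(C)(C)C)C[C@H](C)C=O
F8 | step 13 | (4S,5E,8S,10S)-13-acetoxy-8-[(TBSOCH2-acryloyl)oxy]-1,4-dihydroxygermacra-5,7(11)-dien-2-yn-6,12-olide, C1 epimers | C=C(CO[Si](C)(C)C(C)(C)C)C(=O)O[C@H]1C[C@H](C)C(O)C#C[C@@](C)(O)/C=C3/OC(=O)C(COC(C)=O)=C31
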